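## Retrosynthetic overview

1. Locants follow the tridecane chain of the target: C1 = CH2OH, C2 = CH(NHAc), C3 = C=O, C4–C13 = ten CH2, with C13 on the furan. The main cut is C9–C10, in the middle of the tether. This bond is made last, without protecting groups, by Ni–H-catalysed reductive hydroalkylation of a but-3-enylfuran (furan + C10–C13) with a primary iodo ketone (C1–C9).
2. Enabling feature: the unbranched, heteroatom-free decamethylene tether between the furan α-carbon and the C3 ketone. Cutting at C9–C10 leaves a terminal vinyl group (C10=C11) insulated from the furan ring by C12H2–C13H2. It also leaves a primary C9 centre five methylenes away from the C3 ketone, C2 acetamide and C1 hydroxyl array. Both reacting carbons are therefore unhindered, and no 5- or 6-membered radical closure or 1,5-H shift can reach either sensitive end.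
3. Iodo ketone: the C3–C4 bond comes from a Weinreb ketone synthesis between an L-serine-derived oxazolidine amide (source of C2-(S)) and 6-chlorohexyl Grignard. Boc/acetonide are then exchanged for NHAc/OH, and Cl for I.
4. Furan (the only ring of the target, aromatised before the union): the ring O, the four ring carbons and both ring methyls come from 2,3-dimethylmaleic anhydride. Propyl and butenyl enter by two Grignard 1,2-additions at the two carbonyl carbons, and dehydration of the final lactol aromatises the ring.

Key step: step 7

Remark: the butenolide-stage intermediates are racemic or diastereomeric mixtures. These stereocentres vanish on aromatisation, so no control is needed.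
Assumption: the two Grignard solutions and the L-serine-derived oxazolidine Weinreb amide are bought as such.

## Route

Step 1
Reactants: 1 2,3-dimethylmaleic anhydride; 2 n-propylmagnesium chloride
Product: 3 5-hydroxy-3,4-dimethyl-5-propylfuran-2(5H)-one (racemic)
Conditions: 2 (1.0 equiv) added slowly to 1, THF, −78 → −20 °C; then 1 M HCl
Reagents that add atoms: none
Why: Mono-1,2-addition of a Grignard reagent to a cyclic anhydride should stop after one addition because the reagent is dosed slowly into symmetrical 1 at low temperature, the first adduct rests as a poorly electrophilic magnesium lactolate/keto-carboxylate, the fully substituted C=C blocks conjugate addition, and acidification closes the pseudo-acid 3, whose racemic stereocentre is erased in step 3.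

Step 2
Reactants: 3 5-hydroxy-3,4-dimethyl-5-propylfuran-2(5H)-one
Product: 5 butenolide 3,4-dimethyl-5-propylfuran-2(5H)-one (racemic), via hydroxy acid 4 (not isolated)
Conditions: NaOH (1.0 equiv), NaBH4, EtOH–H2O, 0 °C → rt; then 2 M HCl, rt
Reagents that add atoms: none
Why: Borohydride reduction of the ring-opened γ-keto carboxylate followed by acid-induced lactonisation is the usual way from 5-hydroxybutenolides to butenolides and should work here because the Z-tetrasubstituted alkene holds the new hydroxyl next to the carboxyl group and resists 1,4-reduction; C5 is racemic and is erased in step 3.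

Step 3
Reactants: 5 3,4-dimethyl-5-propylfuran-2(5H)-one; 6 but-3-en-1-ylmagnesium bromide
Product: 8 2-(but-3-en-1-yl)-3,4-dimethyl-5-propylfuran, via lactol 7 (not isolated)
Conditions: LaCl3·2LiCl (1.0 equiv), 6 (1.15 equiv), THF, −78 → −30 °C; then 1 M HCl, Et2O, 0 °C → rt; product kept under Ar
Reagents that add atoms: none
Why: Lanthanide-assisted 1,2-addition of a Grignard reagent to the lactone carbonyl (the β-carbon is fully substituted, so there is no 1,4-addition, and the lanthanum salt disfavours γ-deprotonation) should give a cyclic lactolate that stays closed at low temperature, and acid then dehydrates lactol 7 irreversibly to the aromatic ring (butenolide-to-furan aromatisation).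

Step 4
Reactants: 9 1-bromo-6-chlorohexane; 10 tert-butyl (4S)-4-[methoxy(methyl)carbamoyl]-2,2-dimethyl-1,3-oxazolidine-3-carboxylate
Product: 12 tert-butyl (4S)-4-(7-chloroheptanoyl)-2,2-dimethyl-1,3-oxazolidine-3-carboxylate, via 6-chlorohexylmagnesium bromide 11 (not isolated)
Conditions: 9, Mg, THF, 35 °C; then 10, THF, −20 → 0 °C; cold 1 M HCl quench
Reagents that add atoms: none
Why: In this Weinreb ketone synthesis, magnesium inserts into C–Br and leaves C–Cl, the chelated tetrahedral adduct prevents over-addition, and the oxazolidine ring holds the C4–H out of alignment with the carbonyl, so the L-serine stereocentre should be carried over unchanged.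

Step 5
Reactants: 12 tert-butyl (4S)-4-(7-chloroheptanoyl)-2,2-dimethyl-1,3-oxazolidine-3-carboxylate
Product: 14 N-[(2S)-9-chloro-1-hydroxy-3-oxononan-2-yl]acetamide, via aminoketone hydrochloride 13 (not isolated)
Conditions: 4 M HCl in dioxane, H2O (5 equiv), 0 °C → rt; evaporate; then Ac2O (1.05 equiv), NaHCO3, EtOAc–H2O, 0 °C
Reagents that add atoms: acetic anhydride, CC(=O)OC(C)=O
Why: Acidolysis removes Boc and the N,O-acetonide in one operation (before the acid-sensitive furan is present) to give the configurationally stable ammonium salt, and Schotten–Baumann N-acetylation at 0 °C should trap the liberated amine faster than it can epimerise or self-condense and faster than the primary alcohol is acylated.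

Step 6
Reactants: 14 N-[(2S)-9-chloro-1-hydroxy-3-oxononan-2-yl]acetamide
Product: 15 N-[(2S)-1-hydroxy-9-iodo-3-oxononan-2-yl]acetamide
Conditions: NaI (5 equiv), acetone, reflux, dark
Reagents that add atoms: sodium iodide, [Na+].[I-]
Why: In this Finkelstein reaction, SN2 halide exchange at the unhindered primary chloride is driven by precipitation of NaCl under neutral conditions that do not touch C2.

Step 7
Reactants: 8 2-(but-3-en-1-yl)-3,4-dimethyl-5-propylfuran; 15 N-[(2S)-1-hydroxy-9-iodo-3-oxononan-2-yl]acetamide
Product: 16 N-[(2S)-13-(3,4-dimethyl-5-propylfuran-2-yl)-1-hydroxy-3-oxotridecan-2-yl]acetamide (CNP0315214.1)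
Conditions: 8 (1.5 equiv), NiBr2·diglyme (10 mol %), 4,4′-di-tert-butyl-2,2′-bipyridine (12 mol %), (EtO)2MeSiH (2.5 equiv), Na2CO3 (2.0 equiv), DMA, 25 °C, Ar, dark; aq. NH4Cl work-up
Reagents that add atoms: none
Why: A bipyridine-ligated Ni–H, regenerated each turnover from the nickel halide, the hydrosilane and carbonate, should add across the monosubstituted C10=C11 bond of 8 with nickel at the terminal carbon C10, low-valent nickel should abstract iodine from 15 to give the primary C9 radical, this radical is captured at the alkylnickel centre, and reductive elimination from the dialkylnickel(III) species forms C9–C10. The closest known reaction type is the Ni–H-catalysed anti-Markovnikov reductive hydroalkylation of unactivated terminal alkenes with unactivated primary alkyl iodides, a radical/organonickel alkyl–alkyl union that needs no stoichiometric organometallic and whose scope covers ketones, secondary amides and free alcohols. No ring is closed and no stereocentre is created; C2 is a spectator that must only be preserved. Cross-coupling over homo-coupling is secured because the partners enter the cycle by different elementary steps (hydrometalation for the alkene, halogen abstraction for the iodide), and linear regiochemistry is secured because the primary alkylnickel is the isomer that couples, so any chain walking along C11–C13 is funnelled back to C10. The division of roles protects both sensitive ends: the furan-bearing half is never a free radical, so attack on the electron-rich ring or abstraction of the furfurylic C13–H is not in play, and the C9 radical could reach the C3 carbonyl only by 7-membered closure, C4–H only by a 1,6-shift and the captodative C2–H only by a 1,8-shift. The non-oxidising, non-acidic medium spares the tetraalkylfuran, and the insoluble weak base at room temperature should leave the base-labile α-acetamido-β-hydroxy ketone and its configuration intact.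

## Compound list

1 | 2,3-dimethylmaleic anhydride (3,4-dimethylfuran-2,5-dione) | CC1=C(C)C(=O)OC1=O | starting material
2 | n-propylmagnesium chloride | CCC[Mg]Cl | starting material
3 | 5-hydroxy-3,4-dimethyl-5-propylfuran-2(5H)-one (racemic) | CCCC1(O)OC(=O)C(C)=C1C | intermediate
4 | (2Z)-4-hydroxy-2,3-dimethylhept-2-enoic acid (racemic, not isolated) | CCCC(O)/C(C)=C(/C)C(O)=O | intermediate
5 | 3,4-dimethyl-5-propylfuran-2(5H)-one (racemic) | CCCC1OC(=O)C(C)=C1C | intermediate
6 | but-3-en-1-ylmagnesium bromide | C=CCC[Mg]Br | starting material
7 | 2-(but-3-en-1-yl)-3,4-dimethyl-5-propyl-2,5-dihydrofuran-2-ol (diastereomer mixture, not isolated) | C=CCCC1(O)OC(CCC)C(C)=C1C | intermediate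
8 | 2-(but-3-en-1-yl)-3,4-dimethyl-5-propylfuran | C=CCCc1oc(CCC)c(C)c1C | intermediate
9 | 1-bromo-6-chlorohexane | ClCCCCCCBr | starting material
10 | tert-butyl (4S)-4-[methoxy(methyl)carbamoyl]-2,2-dimethyl-1,3-oxazolidine-3-carboxylate | CON(C)C(=O)[C@@H]1COC(C)(C)N1C(=O)OC(C)(C)C | starting material
11 | 6-chlorohexylmagnesium bromide (not isolated) | ClCCCCCC[Mg]Br | intermediate
12 | tert-butyl (4S)-4-(7-chloroheptanoyl)-2,2-dimethyl-1,3-oxazolidine-3-carboxylate | ClCCCCCCC(=O)[C@@H]1COC(C)(C)N1C(=O)OC(C)(C)C | intermediate
13 | (2S)-9-chloro-1-hydroxy-3-oxononan-2-aminium chloride (not isolated) | ClCCCCCCC(=O)[C@H](CO)[NH3+].[Cl-] | intermediate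
14 | N-[(2S)-9-chloro-1-hydroxy-3-oxononan-2-yl]acetamide | ClCCCCCCC(=O)[C@H](CO)NC(C)=O | intermediate
15 | N-[(2S)-1-hydroxy-9-iodo-3-oxononan-2-yl]acetamide | ICCCCCCC(=O)[C@H](CO)NC(C)=O | intermediate
16 | N-[(2S)-13-(3,4-dimethyl-5-propylfuran-2-yl)-1-hydroxy-3-oxotridecan-2-yl]acetamide | CCCc1oc(CCCCCCCCCCC(=O)[C@H](CO)NC(C)=O)c(C)c1C | target

## Count and risks

Total step count: 7. Longest linear sequence: 4 steps (steps 1, 2, 3, 7 or steps 4, 5, 6, 7).

**Step 7.**
- What may go wrong:
  - slow epimerisation at C2 or β-elimination of the C1 hydroxyl on the carbonate surface;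
  - hydrosilylation of the C3 ketone;
  - binding of nickel by the amido alcohol;
  - hydrodeiodination outrunning the coupling.
- The fallback sets out from 8 and 15 and comes back at 16. It replaces the reductive coupling by a two-stage hydroboration/B-alkyl Suzuki–Miyaura union on a ring-protected iodide.
- Alkene 8 is hydroborated with 9-BBN-H (THF, rt) to 9-[4-(3,4-dimethyl-5-propylfuran-2-yl)butyl]-9-borabicyclo[3.3.1]nonane F1.
- Iodide 15 is closed with 2,2-dimethoxypropane and catalytic camphorsulfonic acid to the temporary N,O-acetonide 1-[(4S)-3-acetyl-2,2-dimethyl-1,3-oxazolidin-4-yl]-7-iodoheptan-1-one F2. This removes the OH and NH protons and holds the C–H at the stereocentre out of alignment with the carbonyl.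
- Pd(PPh3)4 and K3PO4 in dioxane at 60 °C join the two at the same C9–C10 bond to give 1-[(4S)-3-acetyl-2,2-dimethyl-1,3-oxazolidin-4-yl]-11-(3,4-dimethyl-5-propylfuran-2-yl)undecan-1-one F3.
- Catalytic p-TsOH in aqueous MeOH at rt opens the acetonide to 16.

**Step 3.**
- What may go wrong: γ-deprotonation of the butenolide instead of addition, or ring opening of the lactolate followed by a second addition.
- The fallback sets out from 5 and comes back at 8. It builds the side chain on the finished furan instead.
- Butenolide 5 is reduced with DIBAL-H (CH2Cl2, −78 °C) to the lactol 3,4-dimethyl-5-propyl-2,5-dihydrofuran-2-ol F4. This loses water on acidic work-up to give 3,4-dimethyl-2-propylfuran F5.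
- The only free ring position of F5 adds to acrolein under catalytic acid (Friedel–Crafts-type conjugate addition) to give 3-(3,4-dimethyl-5-propylfuran-2-yl)propanal F6.
- Wittig methylenation (Ph3P=CH2, THF, 0 °C) gives 8.

**Step 5.**
- What may go wrong: epimerisation or self-condensation of the liberated α-amino ketone before it is acylated, or competing O-acetylation.
- The fallback sets out from 10 (and uses 11) and comes back at 14. It changes the order of events so that no free amino ketone ever exists.
- Amide 10 is deprotected first (4 M HCl in dioxane, H2O) to (2S)-2-amino-3-hydroxy-N-methoxy-N-methylpropanamide hydrochloride F7, an amino amide that neither epimerises readily nor self-condenses.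
- Schotten–Baumann acetylation gives (2S)-2-acetamido-3-hydroxy-N-methoxy-N-methylpropanamide F8.
- After removal of the OH and NH protons with i-PrMgCl (2 equiv, −20 °C), Grignard reagent 11 adds in a Weinreb ketone synthesis to give 14 directly.

## Further compounds

F1 | step 7 | 9-[4-(3,4-dimethyl-5-propylfuran-2-yl)butyl]-9-borabicyclo[3.3.1]nonane | CCCc1oc(CCCCB2C3CCCC2CCC3)c(C)c1C
F2 | step 7 | 1-[(4S)-3-acetyl-2,2-dimethyl-1,3-oxazolidin-4-yl]-7-iodoheptan-1-one | ICCCCCCC(=O)[C@@H]1COC(C)(C)N1C(C)=O
F3 | step 7 | 1-[(4S)-3-acetyl-2,2-dimethyl-1,3-oxazolidin-4-yl]-11-(3,4-dimethyl-5-propylfuran-2-yl)undecan-1-one | CCCc1oc(CCCCCCCCCCC(=O)[C@@H]2COC(C)(C)N2C(C)=O)c(C)c1C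
F4 | step 3 | 3,4-dimethyl-5-propyl-2,5-dihydrofuran-2-ol | CCCC1OC(O)C(C)=C1C
F5 | step 3 | 3,4-dimethyl-2-propylfuran | CCCc1occ(C)c1C
F6 | step 3 | 3-(3,4-dimethyl-5-propylfuran-2-yl)propanal | CCCc1oc(CCC=O)c(C)c1C
F7 | step 5 | (2S)-2-amino-3-hydroxy-N-methoxy-N-methylpropanamide hydrochloride | CON(C)C(=O)[C@H](CO)[NH3+].[Cl-]
F8 | step 5 | (2S)-2-acetamido-3-hydroxy-N-methoxy-N-methylpropanamide | CON(C)C(=O)[C@H](CO)NC(C)=O
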